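**Retrosynthetic overview**

- Alopecurone G ⇐ bis-silyl flavanone (fluoride desilylation) ⇐ 7-silyloxy-8-lavandulylchromone + arylboronic acid; a Rh-catalysed asymmetric 1,4-arylation sets C2.
- Chromone ⇐ lavandulyl-bearing 1-methoxy-1,3-bis(silyloxy)diene + penta-1,4-diyn-3-one. In one flask a [4+2]/aromatisation builds ring A, then an amine-triggered 6-endo closure onto the second alkyne builds ring C; ring B is bought.
- Diene ⇐ methyl acetoacetate + (S)-lavandulyl iodide, so the side chain sits on the central carbon of a 1,3-dicarbonyl (future C8) before any ring exists.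
- (S)-Lavandulyl iodide ⇐ Evans deconjugative prenylation of an N-(3-methylbut-2-enoyl)oxazolidinone, which sets the side-chain stereocentre.

Assumption: the SMILES is read as 2S at the flavanone carbon and 2R in the lavandulyl chain; penta-1,4-diyn-3-ol and 4-bromo-3-methoxyphenol are bought as catalogue reagents.

**Route**

Step 1
Reactants: 1 (4S)-4-benzyl-1,3-oxazolidin-2-one; 2 3-methylbut-2-enoyl chloride
Product: 4 (4S)-4-benzyl-3-(3-methylbut-2-enoyl)-1,3-oxazolidin-2-one, via lithium oxazolidinide 3 (not isolated)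
Conditions: n-BuLi, THF, −78 °C; then 2, −78 → 0 °C
Reagents that add atoms: none
Why: N-acylation of the lithiated Evans auxiliary by the acid chloride; no new stereocentre.

Step 2
Reactants: 4 (4S)-4-benzyl-3-(3-methylbut-2-enoyl)-1,3-oxazolidin-2-one; 5 1-bromo-3-methylbut-2-ene (prenyl bromide)
Product: 7 (4S)-4-benzyl-3-[(2S)-5-methyl-2-(prop-1-en-2-yl)hex-4-enoyl]-1,3-oxazolidin-2-one, via sodium dienolate 6 (not isolated)
Conditions: NaN(SiMe3)2, THF, −78 °C; then 5, −78 → −40 °C
Reagents that add atoms: none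
Why: Evans asymmetric alkylation in its deconjugative form: γ-deprotonation gives the chelated (Z)-dienolate, which is prenylated at the α-carbon on the face opposite the benzyl group, giving the (S) centre (the same spatial arrangement is 2R once this carbonyl carbon is the CH2 on ring A).

Step 3
Reactants: 7 (4S)-4-benzyl-3-[(2S)-5-methyl-2-(prop-1-en-2-yl)hex-4-enoyl]-1,3-oxazolidin-2-one
Product: 8 (2S)-5-methyl-2-(prop-1-en-2-yl)hex-4-en-1-ol [(S)-lavandulol]
Conditions: LiBH4, MeOH (1 equiv), THF, 0 °C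
Reagents that add atoms: none
Why: Hydride reduction cleaves the imide to the primary alcohol and frees the auxiliary; the centre is no longer α to a carbonyl and cannot epimerise.

Step 4
Reactants: 8 (2S)-5-methyl-2-(prop-1-en-2-yl)hex-4-en-1-ol
Product: 9 (3S)-3-(iodomethyl)-2,6-dimethylhepta-1,5-diene [(S)-lavandulyl iodide]
Conditions: PPh3, I2, imidazole, CH2Cl2, 0 °C → rt
Reagents that add atoms: iodine, II
Why: Appel-type iodination of a primary alcohol; the stereocentre is one carbon away and is not involved.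

Step 5
Reactants: 9 (3S)-3-(iodomethyl)-2,6-dimethylhepta-1,5-diene; 10 methyl 3-oxobutanoate (methyl acetoacetate)
Product: 11 methyl (4R)-2-acetyl-7-methyl-4-(prop-1-en-2-yl)oct-6-enoate (both C2 epimers)
Conditions: K2CO3, DMF, 50 °C (10 in twofold excess)
Reagents that add atoms: none
Why: Acetoacetic ester C-alkylation with a primary iodide puts the side chain on the carbon that becomes C8, between the two future ring-A oxygens; the new C2 centre becomes sp2 in step 6.

Step 6
Reactants: 11 methyl (4R)-2-acetyl-7-methyl-4-(prop-1-en-2-yl)oct-6-enoate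
Product: 12 methyl (4R)-7-methyl-4-(prop-1-en-2-yl)-2-{1-[(triisopropylsilyl)oxy]ethylidene}oct-6-enoate (E/Z mixture)
Conditions: i-Pr3SiOTf, Et3N, CH2Cl2, 0 °C → rt
Reagents that add atoms: triisopropylsilyl trifluoromethanesulfonate, CC(C)[Si](OS(=O)(=O)C(F)(F)F)(C(C)C)C(C)C
Why: Soft enolisation and O-silylation of the β-keto ester gives a robust silyl enol ether whose oxygen becomes the protected 7-OH; any terminal enol ether regioisomer converges to the same diene in step 7.

Step 7
Reactants: 12 methyl (4R)-7-methyl-4-(prop-1-en-2-yl)-2-{1-[(triisopropylsilyl)oxy]ethylidene}oct-6-enoate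
Product: 13 [(1-methoxy-2-{[(2R)-5-methyl-2-(prop-1-en-2-yl)hex-4-en-1-yl]}-3-[(triisopropylsilyl)oxy]buta-1,3-dien-1-yl)oxy]trimethylsilane (used crude)
Conditions: LiN(i-Pr)2, Me3SiCl (present from the start), THF, −78 → 0 °C
Reagents that add atoms: chlorotrimethylsilane, C[Si](C)(C)Cl
Why: Deprotonation of the silyloxy enoate and O-silylation of the ester dienolate, the standard preparation of Chan-type 1-methoxy-1,3-bis(silyloxy)dienes; no stereocentre is formed.

Step 8
Reactants: 14 penta-1,4-diyn-3-ol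
Product: 15 penta-1,4-diyn-3-one (kept as a filtered CH2Cl2 solution)
Conditions: MnO2, CH2Cl2, 0 °C → rt; filter
Reagents that add atoms: none
Why: MnO2 oxidation of a doubly propargylic alcohol; the ketone is unstable neat and is therefore used in solution.

Step 9
Reactants: 13 the silyl ketene acetal diene; 15 penta-1,4-diyn-3-one
Product: 19 8-[(2R)-5-methyl-2-(prop-1-en-2-yl)hex-4-en-1-yl]-7-[(triisopropylsilyl)oxy]-4H-chromen-4-one, via cyclohexadiene cycloadduct 16 (not isolated), via hydroxyaryl ethynyl ketone 17 (not isolated), via diethylamino enaminone 18 (not isolated)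
Conditions: 15 (1.5 equiv), toluene/CH2Cl2, 0 °C → rt; then Et2NH (3 equiv), EtOH, rt
Reagents that add atoms: none
Why: Proposed new method: the ketene acetal diene adds across one alkyne of the cross-conjugated diynone with its CH2 terminus at the alkyne CH (closest known type: Diels–Alder of Chan/Brassard dienes with ynones), ethanolysis of the Me3Si ether collapses the mixed ketal with loss of MeOH to the phenol (ring A), and Et2NH adds to the second alkyne to give an enaminone that the ortho-phenol displaces 6-endo (closest known type: amine-mediated chromone formation from 2-hydroxyaryl ynones, ring C); only the use of the diynone as a two-ring linchpin is untested, and no stereocentre is formed or touched.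

Step 10
Reactants: 20 4-bromo-3-methoxyphenol
Product: 21 (4-bromo-3-methoxyphenoxy)triisopropylsilane
Conditions: i-Pr3SiCl, imidazole, DMF, rt
Reagents that add atoms: chlorotriisopropylsilane, CC(C)[Si](Cl)(C(C)C)C(C)C
Why: Imidazole-promoted silylation protects the future 4'-OH with the same group as the 7-OH, so both are removed together at the end.

Step 11
Reactants: 21 (4-bromo-3-methoxyphenoxy)triisopropylsilane
Product: 23 {2-methoxy-4-[(triisopropylsilyl)oxy]phenyl}boronic acid, via aryllithium 22 (not isolated)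
Conditions: n-BuLi, THF, −78 °C; B(O-i-Pr)3, −78 °C → rt; 1 M HCl work-up
Reagents that add atoms: triisopropyl borate, CC(C)OB(OC(C)C)OC(C)C; water, O
Why: Bromine–lithium exchange, trapping by the borate and hydrolysis (lithiation–borylation); the aryl silyl ether is stable to n-BuLi at −78 °C.

Step 12
Reactants: 19 the 7-silyloxy-8-lavandulylchromone; 23 {2-methoxy-4-[(triisopropylsilyl)oxy]phenyl}boronic acid
Product: 24 (2S)-2-{2-methoxy-4-[(triisopropylsilyl)oxy]phenyl}-8-[(2R)-5-methyl-2-(prop-1-en-2-yl)hex-4-en-1-yl]-7-[(triisopropylsilyl)oxy]-2,3-dihydro-4H-chromen-4-one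
Conditions: 23 (3 equiv), [Rh(OH)(cod)]2 (2.5 mol %; cod = cycloocta-1,5-diene), (S)-MeO-F12-BIPHEP (6 mol %), toluene/H2O 10:1, 40 °C
Reagents that add atoms: none
Why: Hayashi–Miyaura-type Rh-catalysed asymmetric 1,4-addition of an arylboronic acid to a chromone; the (S)-biaryl diphosphine delivers aryl to the enone face that gives (S)-3-arylcyclohexanones from cyclohex-2-enone, which maps onto 2S here under catalyst control independent of the remote side-chain centre, and base-free conditions suppress retro-oxa-Michael opening.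

Step 13
Reactants: 24 the bis-silyl flavanone
Product: 25 Alopecurone G, (2S)-7-hydroxy-2-(4-hydroxy-2-methoxyphenyl)-8-[(2R)-5-methyl-2-(prop-1-en-2-yl)hex-4-en-1-yl]-2,3-dihydro-4H-chromen-4-one
Conditions: Bu4NF, AcOH (1:1, 2.4 equiv each), THF, 0 °C
Reagents that add atoms: none
Why: Fluoride cleavage of both aryl silyl ethers, buffered with AcOH so that no phenoxide opens ring C (which would racemise C2) and no strong acid reaches the side-chain alkenes.

**Compound list**

1 | (4S)-4-benzyl-1,3-oxazolidin-2-one | O=C1N[C@@H](Cc2ccccc2)CO1 | starting material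
2 | 3-methylbut-2-enoyl chloride | CC(C)=CC(=O)Cl | starting material
3 | lithium (4S)-4-benzyl-2-oxo-1,3-oxazolidin-3-ide | [Li+].O=C1[N-][C@@H](Cc2ccccc2)CO1 | intermediate (not isolated)
4 | (4S)-4-benzyl-3-(3-methylbut-2-enoyl)-1,3-oxazolidin-2-one | CC(C)=CC(=O)N1[C@@H](Cc2ccccc2)COC1=O | intermediate
5 | 1-bromo-3-methylbut-2-ene | CC(C)=CCBr | starting material
6 | sodium (1Z)-1-[(4S)-4-benzyl-2-oxo-1,3-oxazolidin-3-yl]-3-methylbuta-1,3-dien-1-olate | [Na+].C=C(C)/C=C(\[O-])N1[C@@H](Cc2ccccc2)COC1=O | intermediate (not isolated)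
7 | (4S)-4-benzyl-3-[(2S)-5-methyl-2-(prop-1-en-2-yl)hex-4-enoyl]-1,3-oxazolidin-2-one | C=C(C)[C@H](CC=C(C)C)C(=O)N1[C@@H](Cc2ccccc2)COC1=O | intermediate
8 | (2S)-5-methyl-2-(prop-1-en-2-yl)hex-4-en-1-ol | C=C(C)[C@H](CC=C(C)C)CO | intermediate
9 | (3S)-3-(iodomethyl)-2,6-dimethylhepta-1,5-diene | C=C(C)[C@H](CC=C(C)C)CI | intermediate
10 | methyl 3-oxobutanoate | CC(=O)CC(=O)OC | starting material
11 | methyl (4R)-2-acetyl-7-methyl-4-(prop-1-en-2-yl)oct-6-enoate | C=C(C)[C@H](CC=C(C)C)CC(C(C)=O)C(=O)OC | intermediate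
12 | methyl (4R)-7-methyl-4-(prop-1-en-2-yl)-2-{1-[(triisopropylsilyl)oxy]ethylidene}oct-6-enoate | C=C(C)[C@H](CC=C(C)C)CC(C(=O)OC)=C(C)O[Si](C(C)C)(C(C)C)C(C)C | intermediate
13 | [(1-methoxy-2-{[(2R)-5-methyl-2-(prop-1-en-2-yl)hex-4-en-1-yl]}-3-[(triisopropylsilyl)oxy]buta-1,3-dien-1-yl)oxy]trimethylsilane | C=C(C)[C@H](CC=C(C)C)CC(C(=C)O[Si](C(C)C)(C(C)C)C(C)C)=C(OC)O[Si](C)(C)C | intermediate
14 | penta-1,4-diyn-3-ol | C#CC(O)C#C | starting material
15 | penta-1,4-diyn-3-one | C#CC(=O)C#C | intermediate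
16 | 1-{6-methoxy-5-[(2R)-5-methyl-2-(prop-1-en-2-yl)hex-4-en-1-yl]-4-[(triisopropylsilyl)oxy]-6-[(trimethylsilyl)oxy]cyclohexa-1,4-dien-1-yl}prop-2-yn-1-one | C=C(C)[C@H](CC=C(C)C)CC1=C(O[Si](C(C)C)(C(C)C)C(C)C)CC=C(C(=O)C#C)C1(OC)O[Si](C)(C)C | intermediate (not isolated)
17 | 1-{2-hydroxy-3-[(2R)-5-methyl-2-(prop-1-en-2-yl)hex-4-en-1-yl]-4-[(triisopropylsilyl)oxy]phenyl}prop-2-yn-1-one | C=C(C)[C@H](CC=C(C)C)Cc1c(O[Si](C(C)C)(C(C)C)C(C)C)ccc(C(=O)C#C)c1O | intermediate (not isolated)
18 | (2E)-3-(diethylamino)-1-{2-hydroxy-3-[(2R)-5-methyl-2-(prop-1-en-2-yl)hex-4-en-1-yl]-4-[(triisopropylsilyl)oxy]phenyl}prop-2-en-1-one | C=C(C)[C@H](CC=C(C)C)Cc1c(O[Si](C(C)C)(C(C)C)C(C)C)ccc(C(=O)/C=C/N(CC)CC)c1O | intermediate (not isolated)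
19 | 8-[(2R)-5-methyl-2-(prop-1-en-2-yl)hex-4-en-1-yl]-7-[(triisopropylsilyl)oxy]-4H-chromen-4-one | C=C(C)[C@H](CC=C(C)C)Cc1c(O[Si](C(C)C)(C(C)C)C(C)C)ccc2c1OC=CC2=O | intermediate
20 | 4-bromo-3-methoxyphenol | COc1cc(O)ccc1Br | starting material
21 | (4-bromo-3-methoxyphenoxy)triisopropylsilane | COc1cc(O[Si](C(C)C)(C(C)C)C(C)C)ccc1Br | intermediate
22 | {2-methoxy-4-[(triisopropylsilyl)oxy]phenyl}lithium | [Li]c1ccc(O[Si](C(C)C)(C(C)C)C(C)C)cc1OC | intermediate (not isolated)
23 | {2-methoxy-4-[(triisopropylsilyl)oxy]phenyl}boronic acid | COc1cc(O[Si](C(C)C)(C(C)C)C(C)C)ccc1B(O)O | intermediate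
24 | (2S)-2-{2-methoxy-4-[(triisopropylsilyl)oxy]phenyl}-8-[(2R)-5-methyl-2-(prop-1-en-2-yl)hex-4-en-1-yl]-7-[(triisopropylsilyl)oxy]-2,3-dihydro-4H-chromen-4-one | C=C(C)[C@H](CC=C(C)C)Cc1c(O[Si](C(C)C)(C(C)C)C(C)C)ccc2c1O[C@H](c1ccc(O[Si](C(C)C)(C(C)C)C(C)C)cc1OC)CC2=O | intermediate
25 | Alopecurone G | C=C(C)[C@H](CC=C(C)C)Cc1c(O)ccc2c1O[C@H](c1ccc(O)cc1OC)CC2=O | target

**Step count**

Total: 13 steps. Longest linear sequence: 10 steps (steps 1–7, 9, 12, 13).

**Three steps most likely to fail, with fallbacks**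

Step 9 (one-pot ring A/ring C cascade). The diynone 15 may oligomerise or take up two dienes, or the mixed ketal may aromatise to the methyl ether instead of the phenol. The fallback sets out from 13 and closes the two rings one after the other. Diene 13 and commercial but-3-yn-2-one (toluene, rt, then EtOH with a trace of Et3N) give the acetophenone 1-{2-hydroxy-3-[(2R)-5-methyl-2-(prop-1-en-2-yl)hex-4-en-1-yl]-4-[(triisopropylsilyl)oxy]phenyl}ethan-1-one F1. N,N-Dimethylformamide dimethyl acetal (neat, 60 °C) converts it into the dimethylamino enaminone F2, which closes with loss of Me2NH on warming in EtOH/AcOH. The fallback comes back to the route at 19.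

Step 12 (asymmetric arylation). The ortho-methoxy, electron-rich boronic acid 23 may add slowly or protodeboronate. The fallback sets out from 13, 14 and 21, brings the aryl group in before the stereocentre, and sets C2 by hydride delivery instead. Bromide 21 and an excess of 14 (Pd(OAc)2, XPhos, Cs2CO3, MeCN, 60 °C, copper-free Sonogashira coupling) give the aryl diynol 1-{2-methoxy-4-[(triisopropylsilyl)oxy]phenyl}penta-1,4-diyn-3-ol F3. MnO2 oxidises it to the aryl diynone F4. The step 9 protocol with 13 (cycloaddition at the unsubstituted alkyne, then Et2NH) gives the flavone F5. Copper hydride conjugate reduction (Cu(OAc)2, DTBM-SEGPHOS, (EtO)2MeSiH, t-BuOH, toluene, 0 °C; the ligand enantiomer is chosen by chiral HPLC of the product) comes back to the route at 24.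

Step 7 (hindered tetrasubstituted ketene acetal diene). The diene 13 may not form cleanly or may be too hindered to cycloadd. The fallback sets out from 9 and 15 and attaches the side chain after the rings by sp3–sp2 coupling. Commercial 1-methoxy-1,3-bis(trimethylsilyloxy)buta-1,3-diene and 15 under the step 9 protocol give 7-hydroxy-4H-chromen-4-one F6. N-Iodosuccinimide (DMF, 0 °C) iodinates the position between the two oxygens to give 7-hydroxy-8-iodo-4H-chromen-4-one F7, and i-Pr3SiCl/imidazole gives the silyl ether F8. Iodide 9 is converted with zinc dust and LiCl (THF, 40 °C) into the alkylzinc iodide F9; its stereocentre is β to zinc and is not touched. Negishi coupling of F8 with F9 (Pd(OAc)2, CPhos, THF, rt) comes back to the route at 19.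

**Further compounds**

F1 | step 9 | 1-{2-hydroxy-3-[(2R)-5-methyl-2-(prop-1-en-2-yl)hex-4-en-1-yl]-4-[(triisopropylsilyl)oxy]phenyl}ethan-1-one | C=C(C)[C@H](CC=C(C)C)Cc1c(O[Si](C(C)C)(C(C)C)C(C)C)ccc(C(C)=O)c1O
F2 | step 9 | (2E)-3-(dimethylamino)-1-{2-hydroxy-3-[(2R)-5-methyl-2-(prop-1-en-2-yl)hex-4-en-1-yl]-4-[(triisopropylsilyl)oxy]phenyl}prop-2-en-1-one | C=C(C)[C@H](CC=C(C)C)Cc1c(O[Si](C(C)C)(C(C)C)C(C)C)ccc(C(=O)/C=C/N(C)C)c1O
F3 | step 12 | 1-{2-methoxy-4-[(triisopropylsilyl)oxy]phenyl}penta-1,4-diyn-3-ol | C#CC(O)C#Cc1ccc(O[Si](C(C)C)(C(C)C)C(C)C)cc1OC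
F4 | step 12 | 1-{2-methoxy-4-[(triisopropylsilyl)oxy]phenyl}penta-1,4-diyn-3-one | C#CC(=O)C#Cc1ccc(O[Si](C(C)C)(C(C)C)C(C)C)cc1OC
F5 | step 12 | 2-{2-methoxy-4-[(triisopropylsilyl)oxy]phenyl}-8-[(2R)-5-methyl-2-(prop-1-en-2-yl)hex-4-en-1-yl]-7-[(triisopropylsilyl)oxy]-4H-chromen-4-one | C=C(C)[C@H](CC=C(C)C)Cc1c(O[Si](C(C)C)(C(C)C)C(C)C)ccc2c1OC(c1ccc(O[Si](C(C)C)(C(C)C)C(C)C)cc1OC)=CC2=O
F6 | step 7 | 7-hydroxy-4H-chromen-4-one | O=C1C=COc2cc(O)ccc12
F7 | step 7 | 7-hydroxy-8-iodo-4H-chromen-4-one | O=C1C=COc2c(I)c(O)ccc12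
F8 | step 7 | 8-iodo-7-[(triisopropylsilyl)oxy]-4H-chromen-4-one | CC(C)[Si](Oc1ccc2c(c1I)OC=CC2=O)(C(C)C)C(C)C
F9 | step 7 | [(2S)-5-methyl-2-(prop-1-en-2-yl)hex-4-en-1-yl]zinc iodide | C=C(C)[C@H](CC=C(C)C)C[Zn]I
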